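Remark on locants: C1–C15 are terpenoid locants (C11 = methylidene carbon on C4, C12 = methyl on C5, C13 = methyl on C8, C14 = methyl on C9, C15 = benzylic carbon); C1'–C6' are arene locants (C1' bonded to C15, C2' bearing oxygen, C5' bearing the ester). Systematic names use naphthalene locants; the SMILES strings are authoritative for configuration.

Remark on the structures: the configurations of 22, 23 and 30 were re-derived centre by centre and agree with one another. C4 of 22 must be (S): this places the silyloxy group cis to the C5 methyl in 23 and leads to the (5S,8S,9R,10R) target, so no structure needed correction.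

## Structural features

The target is a sesquiterpenoid phenol: a cis-fused decalin (ring A: C1–C2–C3–C4–C5–C10; ring B: C5–C6–C7–C8–C9–C10) joined through the benzylic methylene C15 on C9 to a methyl 4-hydroxybenzoate, ortho to the phenol and meta to the ester. Ring A carries only the exocyclic methylidene C4=C11, next to the quaternary ring-fusion carbon C5. Ring B carries four contiguous stereocentres, C5 (quaternary, methyl C12), C10 (hydrogen), C9 (quaternary, methyl C14 and C15) and C8 (methyl C13), with C12, H10, C14 and C13 all on one face (5S, 8S, 9R, 10R). The fragile groups are the exocyclic alkene (it moves into ring A under acid and is lost on hydrogenation), the methyl ester (hydrides, hard organometallics, hydroxide) and the free phenol (bases, oxidants); C15 is benzylic and neopentylic, so a cation there invites a 1,2-shift from C9. The real difficulty is the pair of quaternary carbons C5 and C9 flanking C10 in an all-cis, cis-fused array: neither can be epimerised, so the relative configuration must be right when the bonds are made. The key step exploits the fact that the four stereocentres occupy exactly the four sp3 positions that a [4+2] cycloaddition creates in ring B (C5 and C8 from a diene C5=C6–C7=C8, C9 and C10 from a dienophile C9=C10), while ring A is six-membered through the shared C5–C10 bond and can serve as the tether. C4, which ends as an sp2 carbon, can meanwhile carry an oxygen stereocentre that steers the facial sense and is then erased.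

## Logic of the disconnections

30 ⇒ 29. The C4=C11 double bond is cut (methylenation of a C4 ketone). It is cut first because the exocyclic alkene survives neither hydrogenation of C6=C7 nor acid. The gain is that every earlier intermediate is free of the most fragile group. The demand is a methylenation beside the quaternary C5 in the presence of phenol and ester, which is why the phenol is carried as its phenoxide.

29 ⇒ 28 ⇒ 25 (through 26 and 27). No skeletal bond is cut: the C4 carbonyl is traced to the C4 carbinol and the two C15–H bonds to a C15 ketone. An oxygen on C15 is what a dienophile-activating group leaves behind; an oxygen on C4 is what a stereocontrol element leaves behind. The demand is a C15 deoxygenation that spares the benzoate and forms no cation beside C9, which the ortho-quinone methide path of an ortho-acylphenol meets, and an oxidation that spares the phenol.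

25 ⇒ 24 ⇒ 23. Two O–H bonds become O–Si bonds and the C6–C7 single bond becomes C6=C7. This uncovers a cyclohexene in ring B with the four stereocentres on its four sp3 carbons. The demand is a hydrogenation that leaves the hindered aryl ketone alone and a single operation that removes both silyl groups.

23 ⇒ 22 (key disconnection). C5–C10 and C8–C9 are cut, opening rings A and B at once. Both quaternary centres and all four stereocentres are then encoded in three alkene geometries (5Z, 7E, 9Z) and one carbinol centre (C4). The gain is that a bicyclic four-centre problem becomes a chain with one stereocentre. The demand is a cycloaddition that joins two fully substituted termini, takes only the cis-fused path, occurs anti to the C4 silyloxy group, and outruns geometric isomerisation and the 1,5-hydrogen shift of the Z-diene.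

22 ⇒ 18 + 20 (through 21), and 20 ⇒ 19. The C15–C1' bond is cut between carbonyl carbon and arene. This removes the whole arene as a commercial iodophenol and leaves an acyl partner at the right oxidation level. The demand is an aryl nucleophile that tolerates its own methyl ester, a phenol protecting group that survives it, and an acylation that stops at the ketone.

18 ⇒ 17 ⇒ 14 + 15 (through 16). The C9=C10 double bond is cut, after exchanging amide for ester. A trisubstituted (Z)-enoate is the normal outcome of a Still–Gennari olefination, and C9, C14 and C15 come from one commercial phosphonate. The demand is high Z selectivity, because the C9 configuration of 23 is decided here.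

14 ⇒ 13 ⇒ 12 ⇒ 11. Functional-group changes only: the C10 aldehyde from the primary alcohol, and the C4–O–Si and C10–O–Si bonds. The C10 oxygen has to stay masked while organometallic chemistry runs at the other end. The demand is selective removal of the primary silyl ether beside the secondary dienylic one without ionising the C4–O bond.

11 ⇒ 9 + 10. The C6–C7 single bond of the diene is cut between two sp2 carbons. Each alkene geometry is then fixed in a separate, geometrically pure partner and transferred with retention; this avoids a lactol that could aromatise to a furan and an olefination of uncertain E selectivity. The demand is an iodide with iodine cis to C4.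

9 ⇒ 7 (through 8). The C5–C12 bond and the carbon–iodine bond at C6 are cut, revealing a terminal alkyne. Alkoxide-directed anti-carbomagnesiation puts methyl on C5 and metal on C6 cis to C4; syn-carbometalation would give the wrong isomer. The demand is regio- and anti-selectivity on a secondary propargylic alcohol.

7 ⇒ 6 ⇒ 5. The C4–H bond is cut (carbinol to alkynyl ketone), with the alkyne C–H traced to C–Si. This is where absolute configuration enters, by asymmetric transfer hydrogenation. The demand is the (S)-alcohol in high enantiomeric purity, since all later centres are relayed from C4.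

5 ⇒ 4 ⇒ 1 + 2 (through 3). The C4–C5 bond is cut between carbonyl carbon and alkyne, and the C10–O–Si bond is removed. C4, C3, C2, C1 and C10 are the five carbons of 1, already differentiated as acyl and alkoxy ends. The demand is single addition of the acetylide.

## Other disconnections considered

Alternative 1: The cut is C5–C6 of ring B, made by reconnecting C3 to C8, which leads to the bicyclo[2.2.2]octenol A2 (vinyl C6=C7 on the carbinol carbon C8, quaternary C9 in place, ring alkene C4=C5 bearing C12). Forward, KH with 18-crown-6 gives the potassium alkoxide of A2; anionic oxy-Cope rearrangement breaks C3–C8 and forms C5–C6 to give, after protonation, the cis-fused octalone A1.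
- In favour: the charge-accelerated [3,3] shift runs near room temperature, the bicyclic frame permits only cis fusion, C5 becomes quaternary without any approach to a hindered centre from outside, and C9 is set beforehand on a rigid bicycle.
- Against: A1 lacks C13 and C11. The C8 methyl must be added to the ketone and its configuration set afterwards on a flexible cis-decalin. The C3=C4 alkene must be oxygenated at its more hindered carbon to reach the methylidene. The aryl bromide must be carbonylated and the MOM ether removed. A2 itself needs an enantioselective entry.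
- Structure: the chosen plan is ahead, since 23 holds every skeletal carbon but C11 and all four stereocentres, whereas A1 lacks two carbons and the C8 centre.
- Mechanism: the alternative is the equal or the better of the chosen plan, because an oxy-Cope of this substrate class is more firmly precedented and less sterically demanding than a cycloaddition joining two fully substituted termini.
- Step economy: the chosen plan is ahead, with five operations after its key step against an estimated nine or more after A1.

Alternative 2: The cut is at the arene: C15–C1' and O–C2' are both removed, giving the ketal-protected decalin acid A4 and the aryne A6, which would be released from the silyl triflate A5. Forward, CsF generates A6; the carboxylate oxygen of A4 adds at C2', remote from chlorine; the aryl anion at C1' attacks the ester carbonyl and the four-membered intermediate opens to the ortho-hydroxyaryl ketone A3.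
- In favour: phenol and C15–C1' bond arise in one nearly neutral operation, and A3 is the chloro, C4-ketal analogue of 25, so the deoxygenation of step 17 would carry over.
- Against: the step builds no ring and no stereocentre, so the whole cis-decalin must come from an independent synthesis of A4. The acyl shift needs an aryl anion to attack a carbonyl flanked by quaternary C9, where simple protonation to the aryl ester may prevail. The directing chlorine must later be removed, and A5 needs its own preparation.
- Structure: the chosen plan is ahead (two rings and four centres against none).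
- Mechanism: the risk at the hindered carbonyl is about equal, and the alternative is the better on one point: it avoids the ester-bearing arylmagnesium reagent and the phenol protection of steps 12 and 13.
- Step economy: the chosen plan is ahead, because dechlorination, ketal cleavage and the synthesis of A4 are added.

Alternative 3: The cut is C9–C10 of ring B, leading to the 4,4-disubstituted cyclohexadienone A8 (C5 as the quaternary ring carbon; chain C6–C7–C8 ending in the alkene C9=C14H2 that carries the arylmethyl group). Forward, Fe(acac)3 and PhSiH3 deliver a hydrogen atom to C14; the tertiary C9 radical adds 6-exo to C10, one of the two diastereotopic beta-carbons; reduction of the alpha-keto radical gives the cis-fused enone A7.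
- In favour: radical addition tolerates a quaternary–tertiary junction better than a concerted cycloaddition, the conditions are neutral and compatible with benzoate and aryl silyl ether, cis fusion is inherent, and C15 is already a methylene.
- Against: one bond and one ring are formed. Three stereochemical questions (which beta-carbon, hence C5; which face of the C9 radical; both relative to C8) rest on conformational preferences of a flexible chain. A7 carries oxygen at C2, so an enone transposition to C4 and a reduction precede methylenation.
- Structure: the chosen plan is ahead (two rings; four centres fixed by alkene geometry).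
- Mechanism: the alternative is the equal or the better in steric tolerance and functional-group compatibility, and the better in needing no C15 deoxygenation, but it is weaker in stereochemical predictability.
- Step economy: about equal, since what is saved at C15 is spent on the oxygen transposition in ring A.

Key step: step 14

## Route

Step 1
Reactants: 1 δ-valerolactone (tetrahydro-2H-pyran-2-one); 2 ethynyltrimethylsilane
Product: 4 7-hydroxy-1-(trimethylsilyl)hept-1-yn-3-one, via lithium (trimethylsilyl)acetylide 3 (not isolated)
Conditions: 2, n-BuLi, THF, −78 °C; then 1, −78 °C; aq. NH4Cl, −78 °C → rt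
Reagents that add atoms: none
Why: Acylation of an acetylide by a lactone: the tetrahedral lithium alkoxide is stable at −78 °C and collapses to the ynone only on quench, so single addition is expected; 4 equilibrates with its cyclic hemiketal and no stereocentre is formed.

Step 2
Reactants: 4 7-hydroxy-1-(trimethylsilyl)hept-1-yn-3-one
Product: 5 7-[(tert-butyldimethylsilyl)oxy]-1-(trimethylsilyl)hept-1-yn-3-one
Conditions: TBSCl, imidazole, CH2Cl2, 0 °C
Reagents that add atoms: tert-butyldimethylsilyl chloride CC(C)(C)[Si](C)(C)Cl
Why: Standard silylation; the primary hydroxyl of the open-chain form reacts much faster than the tertiary hemiketal hydroxyl, which drains the ring–chain equilibrium to the open ynone.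

Step 3
Reactants: 5 7-[(tert-butyldimethylsilyl)oxy]-1-(trimethylsilyl)hept-1-yn-3-one
Product: 6 (3S)-7-[(tert-butyldimethylsilyl)oxy]-1-(trimethylsilyl)hept-1-yn-3-ol
Conditions: Ru[(S,S)-TsDPEN](p-cymene) (1 mol%), i-PrOH, rt
Reagents that add atoms: none
Why: Noyori asymmetric transfer hydrogenation of an alkynyl ketone, in which the alkyne takes the role of the aryl group of an aryl ketone; the (S,S)-ligand is expected to give the (S)-carbinol at C4, and the enantiomeric complex would be used should the sense prove opposite.

Step 4
Reactants: 6 (3S)-7-[(tert-butyldimethylsilyl)oxy]-1-(trimethylsilyl)hept-1-yn-3-ol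
Product: 7 (3S)-7-[(tert-butyldimethylsilyl)oxy]hept-1-yn-3-ol
Conditions: K2CO3, MeOH, rt
Reagents that add atoms: none
Why: Methanolysis of the alkynyl C–Si bond by methoxide; the primary alkyl silyl ether and the carbinol centre are inert under these conditions.

Step 5
Reactants: 7 (3S)-7-[(tert-butyldimethylsilyl)oxy]hept-1-yn-3-ol
Product: 9 (1Z,3S)-7-[(tert-butyldimethylsilyl)oxy]-1-iodo-2-methylhept-1-en-3-ol, via alkenylmagnesium chelate 8 (not isolated)
Conditions: MeMgBr (3.5 equiv), CuI (15 mol%), THF, −20 °C → rt; then iodine, THF, −60 → 0 °C; aq. Na2S2O3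
Reagents that add atoms: methylmagnesium bromide C[Mg]Br; iodine II
Why: Copper-catalysed anti-carbomagnesiation of a propargylic alkoxide: methyl goes to the proximal alkyne carbon (C5) and magnesium to the terminal carbon (C6) within a five-membered alkoxide chelate, so the C6–Mg bond is cis to C4; iodinolysis with retention gives the (Z)-iodide.

Step 6
Reactants: 9 (1Z,3S)-7-[(tert-butyldimethylsilyl)oxy]-1-iodo-2-methylhept-1-en-3-ol; 10 (E)-4,4,5,5-tetramethyl-2-(prop-1-en-1-yl)-1,3,2-dioxaborolane
Product: 11 (2E,4Z,6S)-10-[(tert-butyldimethylsilyl)oxy]-5-methyldeca-2,4-dien-6-ol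
Conditions: Pd(PPh3)4 (5 mol%), K3PO4, THF/H2O, 45 °C
Reagents that add atoms: none
Why: Suzuki–Miyaura coupling proceeds with retention at both alkenyl carbons, so the 5Z geometry is carried over from 9 and the 7E geometry from 10; the free secondary alcohol and the silyl ether are tolerated.

Step 7
Reactants: 11 (2E,4Z,6S)-10-[(tert-butyldimethylsilyl)oxy]-5-methyldeca-2,4-dien-6-ol
Product: 12 (2E,4Z,6S)-6,10-bis[(tert-butyldimethylsilyl)oxy]-5-methyldeca-2,4-diene
Conditions: TBSCl, imidazole, DMF, rt
Reagents that add atoms: tert-butyldimethylsilyl chloride CC(C)(C)[Si](C)(C)Cl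
Why: Standard silylation of a secondary allylic alcohol; the basic medium avoids ionisation of the dienylic C4–O bond.

Step 8
Reactants: 12 (2E,4Z,6S)-6,10-bis[(tert-butyldimethylsilyl)oxy]-5-methyldeca-2,4-diene
Product: 13 (5S,6Z,8E)-5-[(tert-butyldimethylsilyl)oxy]-6-methyldeca-6,8-dien-1-ol
Conditions: HF·pyridine, pyridine, THF, 0 °C
Reagents that add atoms: none
Why: Buffered fluoride cleaves the unhindered primary silyl ether much faster than the secondary one flanked by the trisubstituted alkene, and the pyridine buffer prevents acid ionisation at C4.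

Step 9
Reactants: 13 (5S,6Z,8E)-5-[(tert-butyldimethylsilyl)oxy]-6-methyldeca-6,8-dien-1-ol
Product: 14 (5S,6Z,8E)-5-[(tert-butyldimethylsilyl)oxy]-6-methyldeca-6,8-dienal
Conditions: Dess–Martin periodinane, NaHCO3, CH2Cl2, 0 °C → rt
Reagents that add atoms: none
Why: Dess–Martin oxidation of a primary alcohol under buffered, neutral conditions that leave the diene and the allylic silyl ether untouched.

Step 10
Reactants: 14 (5S,6Z,8E)-5-[(tert-butyldimethylsilyl)oxy]-6-methyldeca-6,8-dienal; 15 methyl 2-[bis(2,2,2-trifluoroethoxy)phosphoryl]propanoate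
Product: 17 methyl (2Z,7S,8Z,10E)-7-[(tert-butyldimethylsilyl)oxy]-2,8-dimethyldodeca-2,8,10-trienoate, via potassium phosphonate carbanion 16 (not isolated)
Conditions: 15, KN(SiMe3)2, 18-crown-6, THF, −78 °C; then 14, −78 °C
Reagents that add atoms: none
Why: Still–Gennari olefination: the electron-poor phosphonate under dissociating conditions eliminates rapidly from the kinetic adduct and gives the (Z)-2-methyl enoate, placing C15 cis to C1 as the C9/C10 relationship of the cycloadduct requires.

Step 11
Reactants: 17 methyl (2Z,7S,8Z,10E)-7-[(tert-butyldimethylsilyl)oxy]-2,8-dimethyldodeca-2,8,10-trienoate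
Product: 18 (2Z,7S,8Z,10E)-7-[(tert-butyldimethylsilyl)oxy]-N-methoxy-N,2,8-trimethyldodeca-2,8,10-trienamide
Conditions: MeNHOMe·HCl, i-PrMgCl, THF, −20 → 0 °C
Reagents that add atoms: N,O-dimethylhydroxylamine hydrochloride CNOC.Cl
Why: Weinreb amide formation by aminolysis of the ester with the chloromagnesium amide; the amide nucleophile is small enough for the hindered (Z)-enoate and does not touch the alkene geometries.

Step 12
Reactants: 19 methyl 4-hydroxy-3-iodobenzoate
Product: 20 methyl 4-[(tert-butyldimethylsilyl)oxy]-3-iodobenzoate
Conditions: TBSCl, imidazole, DMF, rt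
Reagents that add atoms: tert-butyldimethylsilyl chloride CC(C)(C)[Si](C)(C)Cl
Why: Standard phenol silylation; the non-coordinating silyl ether masks the phenol through the organomagnesium and Lewis-acid steps and prevents oxa-Michael closure of the later ortho-hydroxyaryl enone to a chromanone.

Step 13
Reactants: 20 methyl 4-[(tert-butyldimethylsilyl)oxy]-3-iodobenzoate; 18 (2Z,7S,8Z,10E)-7-[(tert-butyldimethylsilyl)oxy]-N-methoxy-N,2,8-trimethyldodeca-2,8,10-trienamide
Product: 22 methyl 4-[(tert-butyldimethylsilyl)oxy]-3-[(2Z,7S,8Z,10E)-7-[(tert-butyldimethylsilyl)oxy]-2,8-dimethyldodeca-2,8,10-trienoyl]benzoate, via arylmagnesium chloride 21 (not isolated)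
Conditions: 20, i-PrMgCl·LiCl, THF, −40 °C; then 18, −40 → 0 °C; aq. NH4Cl
Reagents that add atoms: none
Why: Iodine–magnesium exchange at −40 °C gives the ester-bearing arylmagnesium reagent without attack on the benzoate, and its addition to the Weinreb amide stops at the chelated tetrahedral intermediate, which releases the aryl ketone only on quench (Weinreb ketone synthesis).

Step 14
Reactants: 22 methyl 4-[(tert-butyldimethylsilyl)oxy]-3-[(2Z,7S,8Z,10E)-7-[(tert-butyldimethylsilyl)oxy]-2,8-dimethyldodeca-2,8,10-trienoyl]benzoate
Product: 23 methyl 4-[(tert-butyldimethylsilyl)oxy]-3-{[(1R,2S,4aS,5S,8aS)-5-[(tert-butyldimethylsilyl)oxy]-1,2,4a-trimethyl-1,2,4a,5,6,7,8,8a-octahydronaphthalen-1-yl]carbonyl}benzoate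
Conditions: Me2AlCl (3 equiv), CH2Cl2, −78 → −20 °C; aq. NaHCO3
Reagents that add atoms: none
Why: Me2AlCl binds the C15 ketone and lowers the LUMO of the C9=C10 enone, so that the concerted but asynchronous [4+2] cycloaddition with the C5=C6–C7=C8 diene can run at low temperature, below the range in which the 1,5-hydrogen shift of the Z-diene (C4–H to C8) or geometric isomerisation competes; the closest known reaction type is the Lewis-acid-promoted intramolecular Diels–Alder reaction of deca-1,7,9-trienones with a (Z)-diene, which gives cis-fused decalins. Ring B closes as the cycloadduct ring through C5–C10 and C8–C9, suprafacially on both partners, and ring A closes in the same event as the six-membered tether ring (C5–C4–C3–C2–C1–C10) through the C5–C10 bond. Because the tether leaves C5 from the inside (Z) position, C1 can reach C10 only in the exo orientation with H10 endo, so the cis ring fusion (C12 cis to H10) is the only mode available. C5 and C8 are controlled by the 5Z and 7E geometries, which put C12 and C13 at the two outside positions and hence on one face of ring B. C10 and C9 are controlled by the (Z)-enone, in which H10 and C14 are cis and both endo, so they join C12 and C13 on that face while the aroyl group ends exo and trans to them. The absolute sense is controlled by C4: to avoid allylic 1,3-strain the C4–H bond lies in the diene plane pointing towards C7, the tether then departs from one diene face and the silyloxy group covers the other, so the dienophile adds anti to the oxygen and the (S) centre gives the silyloxy group cis to C12, as in 23. The selectivities needed are thus diene-face selectivity (secured by C4), cis fusion (secured by the Z attachment of the tether) and integrity of the three alkene geometries up to bond formation (secured by low temperature and by Me2AlCl acting as its own proton scavenger).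

Step 15
Reactants: 23 methyl 4-[(tert-butyldimethylsilyl)oxy]-3-{[(1R,2S,4aS,5S,8aS)-5-[(tert-butyldimethylsilyl)oxy]-1,2,4a-trimethyl-1,2,4a,5,6,7,8,8a-octahydronaphthalen-1-yl]carbonyl}benzoate
Product: 24 methyl 4-[(tert-butyldimethylsilyl)oxy]-3-{[(1R,2S,4aS,5S,8aS)-5-[(tert-butyldimethylsilyl)oxy]-1,2,4a-trimethyldecahydronaphthalen-1-yl]carbonyl}benzoate
Conditions: H2 (1 atm), 10% Pd/C, EtOAc, rt
Reagents that add atoms: none
Why: Heterogeneous hydrogenation of the only C=C bond; C6 and C7 become methylene groups so no stereocentre arises, and the hindered aryl ketone, the benzoate and both silyl ethers are inert under neutral conditions.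

Step 16
Reactants: 24 methyl 4-[(tert-butyldimethylsilyl)oxy]-3-{[(1R,2S,4aS,5S,8aS)-5-[(tert-butyldimethylsilyl)oxy]-1,2,4a-trimethyldecahydronaphthalen-1-yl]carbonyl}benzoate
Product: 25 methyl 4-hydroxy-3-{[(1R,2S,4aS,5S,8aS)-5-hydroxy-1,2,4a-trimethyldecahydronaphthalen-1-yl]carbonyl}benzoate
Conditions: 48% aq. HF, MeCN/THF, rt
Reagents that add atoms: none
Why: Fluoride-assisted cleavage of both Si–O bonds in one operation; the methyl ester and the ketone are stable to aqueous HF and no stereocentre is touched.

Step 17
Reactants: 25 methyl 4-hydroxy-3-{[(1R,2S,4aS,5S,8aS)-5-hydroxy-1,2,4a-trimethyldecahydronaphthalen-1-yl]carbonyl}benzoate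
Product: 28 methyl 4-hydroxy-3-{[(1R,2S,4aS,5S,8aR)-5-hydroxy-1,2,4a-trimethyldecahydronaphthalen-1-yl]methyl}benzoate, via aryl ethyl carbonate 26 (not isolated), via ortho-quinone methide 27 (not isolated)
Conditions: ClCO2Et (1.1 equiv), Et3N, THF, 0 °C; then NaBH4, THF/H2O, 0 °C → rt
Reagents that add atoms: none
Why: Reductive deoxygenation of an ortho-acylphenol through its carbonate: the phenoxide is acylated in preference to the hindered C4 alcohol, borohydride reduces the ketone, the carbonate shifts to the new alkoxide and is expelled by the phenoxide to give the ortho-quinone methide, which takes a second hydride at C15. NaBH4 spares the benzoate and no cation is formed beside quaternary C9.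

Step 18
Reactants: 28 methyl 4-hydroxy-3-{[(1R,2S,4aS,5S,8aR)-5-hydroxy-1,2,4a-trimethyldecahydronaphthalen-1-yl]methyl}benzoate
Product: 29 methyl 4-hydroxy-3-{[(1R,2S,4aS,8aR)-1,2,4a-trimethyl-5-oxodecahydronaphthalen-1-yl]methyl}benzoate
Conditions: Dess–Martin periodinane, NaHCO3, CH2Cl2, 0 °C → rt
Reagents that add atoms: none
Why: Dess–Martin oxidation of the secondary C4 alcohol; the phenol is deactivated by the para ester and is expected to survive, and the ketone has no epimerisable neighbour (C5 is quaternary, C3 is a methylene).

Step 19
Reactants: 29 methyl 4-hydroxy-3-{[(1R,2S,4aS,8aR)-1,2,4a-trimethyl-5-oxodecahydronaphthalen-1-yl]methyl}benzoate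
Product: 30 methyl 4-hydroxy-3-{[(1R,2S,4aS,8aR)-1,2,4a-trimethyl-5-methylidenedecahydronaphthalen-1-yl]methyl}benzoate
Conditions: Ph3PCH3Br (5 equiv), KN(SiMe3)2 (4.5 equiv), toluene/THF, 0 → 80 °C; aq. NH4Cl
Reagents that add atoms: methyltriphenylphosphonium bromide C[P+](c1ccccc1)(c1ccccc1)c1ccccc1.[Br-]
Why: Wittig methylenation of the hindered, unconjugated C4 ketone with excess ylide at elevated temperature; the phenol is present as its phenoxide, which deactivates the para ester towards the ylide, and no alkoxide base is present to attack the ester.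

## Compound list

1 | δ-valerolactone (tetrahydro-2H-pyran-2-one) | O=C1CCCCO1 | starting material
2 | ethynyltrimethylsilane | C#C[Si](C)(C)C | starting material
3 | lithium (trimethylsilyl)acetylide (not isolated) | [Li]C#C[Si](C)(C)C | intermediate
4 | 7-hydroxy-1-(trimethylsilyl)hept-1-yn-3-one | C[Si](C)(C)C#CC(=O)CCCCO | intermediate
5 | 7-[(tert-butyldimethylsilyl)oxy]-1-(trimethylsilyl)hept-1-yn-3-one | C[Si](C)(C)C#CC(=O)CCCCO[Si](C)(C)C(C)(C)C | intermediate
6 | (3S)-7-[(tert-butyldimethylsilyl)oxy]-1-(trimethylsilyl)hept-1-yn-3-ol | C[Si](C)(C)C#C[C@@H](O)CCCCO[Si](C)(C)C(C)(C)C | intermediate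
7 | (3S)-7-[(tert-butyldimethylsilyl)oxy]hept-1-yn-3-ol | C#C[C@@H](O)CCCCO[Si](C)(C)C(C)(C)C | intermediate
8 | (5S)-5-{4-[(tert-butyldimethylsilyl)oxy]butyl}-4-methyl-2,5-dihydro-1,2-oxamagnesole, the cyclic (Z)-alkenylmagnesium alkoxide (not isolated) | CC1=C[Mg]O[C@H]1CCCCO[Si](C)(C)C(C)(C)C | intermediate
9 | (1Z,3S)-7-[(tert-butyldimethylsilyl)oxy]-1-iodo-2-methylhept-1-en-3-ol | I/C=C(/C)[C@@H](O)CCCCO[Si](C)(C)C(C)(C)C | intermediate
10 | (E)-4,4,5,5-tetramethyl-2-(prop-1-en-1-yl)-1,3,2-dioxaborolane | C/C=C/B1OC(C)(C)C(C)(C)O1 | starting material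
11 | (2E,4Z,6S)-10-[(tert-butyldimethylsilyl)oxy]-5-methyldeca-2,4-dien-6-ol | C/C=C/C=C(/C)[C@@H](O)CCCCO[Si](C)(C)C(C)(C)C | intermediate
12 | (2E,4Z,6S)-6,10-bis[(tert-butyldimethylsilyl)oxy]-5-methyldeca-2,4-diene | C/C=C/C=C(/C)[C@@H](O[Si](C)(C)C(C)(C)C)CCCCO[Si](C)(C)C(C)(C)C | intermediate
13 | (5S,6Z,8E)-5-[(tert-butyldimethylsilyl)oxy]-6-methyldeca-6,8-dien-1-ol | C/C=C/C=C(/C)[C@@H](O[Si](C)(C)C(C)(C)C)CCCCO | intermediate
14 | (5S,6Z,8E)-5-[(tert-butyldimethylsilyl)oxy]-6-methyldeca-6,8-dienal | C/C=C/C=C(/C)[C@@H](O[Si](C)(C)C(C)(C)C)CCCC=O | intermediate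
15 | methyl 2-[bis(2,2,2-trifluoroethoxy)phosphoryl]propanoate | COC(=O)C(C)P(=O)(OCC(F)(F)F)OCC(F)(F)F | starting material
16 | potassium salt (carbanion) of 15 (not isolated) | COC(=O)[C-](C)P(=O)(OCC(F)(F)F)OCC(F)(F)F.[K+] | intermediate
17 | methyl (2Z,7S,8Z,10E)-7-[(tert-butyldimethylsilyl)oxy]-2,8-dimethyldodeca-2,8,10-trienoate | C/C=C/C=C(/C)[C@@H](O[Si](C)(C)C(C)(C)C)CCC/C=C(/C)C(=O)OC | intermediate
18 | (2Z,7S,8Z,10E)-7-[(tert-butyldimethylsilyl)oxy]-N-methoxy-N,2,8-trimethyldodeca-2,8,10-trienamide | C/C=C/C=C(/C)[C@@H](O[Si](C)(C)C(C)(C)C)CCC/C=C(/C)C(=O)N(C)OC | intermediate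
19 | methyl 4-hydroxy-3-iodobenzoate | COC(=O)c1ccc(O)c(I)c1 | starting material
20 | methyl 4-[(tert-butyldimethylsilyl)oxy]-3-iodobenzoate | COC(=O)c1ccc(O[Si](C)(C)C(C)(C)C)c(I)c1 | intermediate
21 | {2-[(tert-butyldimethylsilyl)oxy]-5-(methoxycarbonyl)phenyl}magnesium chloride, LiCl complex (not isolated) | COC(=O)c1ccc(O[Si](C)(C)C(C)(C)C)c([Mg]Cl)c1 | intermediate
22 | methyl 4-[(tert-butyldimethylsilyl)oxy]-3-[(2Z,7S,8Z,10E)-7-[(tert-butyldimethylsilyl)oxy]-2,8-dimethyldodeca-2,8,10-trienoyl]benzoate | C/C=C/C=C(/C)[C@@H](O[Si](C)(C)C(C)(C)C)CCC/C=C(/C)C(=O)c1cc(C(=O)OC)ccc1O[Si](C)(C)C(C)(C)C | intermediate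
23 | methyl 4-[(tert-butyldimethylsilyl)oxy]-3-{[(1R,2S,4aS,5S,8aS)-5-[(tert-butyldimethylsilyl)oxy]-1,2,4a-trimethyl-1,2,4a,5,6,7,8,8a-octahydronaphthalen-1-yl]carbonyl}benzoate | CC(C)(C)[Si](C)(C)O[C@H]1CCC[C@@H]2[C@](C)(C(=O)c3cc(C(=O)OC)ccc3O[Si](C)(C)C(C)(C)C)[C@@H](C)C=C[C@]12C | intermediate
24 | methyl 4-[(tert-butyldimethylsilyl)oxy]-3-{[(1R,2S,4aS,5S,8aS)-5-[(tert-butyldimethylsilyl)oxy]-1,2,4a-trimethyldecahydronaphthalen-1-yl]carbonyl}benzoate | CC(C)(C)[Si](C)(C)O[C@H]1CCC[C@@H]2[C@](C)(C(=O)c3cc(C(=O)OC)ccc3O[Si](C)(C)C(C)(C)C)[C@@H](C)CC[C@]12C | intermediate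
25 | methyl 4-hydroxy-3-{[(1R,2S,4aS,5S,8aS)-5-hydroxy-1,2,4a-trimethyldecahydronaphthalen-1-yl]carbonyl}benzoate | O[C@H]1CCC[C@@H]2[C@](C)(C(=O)c3cc(C(=O)OC)ccc3O)[C@@H](C)CC[C@]12C | intermediate
26 | methyl 4-[(ethoxycarbonyl)oxy]-3-{[(1R,2S,4aS,5S,8aS)-5-hydroxy-1,2,4a-trimethyldecahydronaphthalen-1-yl]carbonyl}benzoate (not isolated) | O[C@H]1CCC[C@@H]2[C@](C)(C(=O)c3cc(C(=O)OC)ccc3OC(=O)OCC)[C@@H](C)CC[C@]12C | intermediate
27 | ortho-quinone methide, methyl 3-[(5-hydroxy-1,2,4a-trimethyldecahydronaphthalen-1-yl)methylidene]-4-oxocyclohexa-1,5-diene-1-carboxylate, ring centres as in 25 (not isolated) | O[C@H]1CCC[C@@H]2[C@](C)(C=C3C=C(C(=O)OC)C=CC3=O)[C@@H](C)CC[C@]12C | intermediate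
28 | methyl 4-hydroxy-3-{[(1R,2S,4aS,5S,8aR)-5-hydroxy-1,2,4a-trimethyldecahydronaphthalen-1-yl]methyl}benzoate | O[C@H]1CCC[C@@H]2[C@](C)(Cc3cc(C(=O)OC)ccc3O)[C@@H](C)CC[C@]12C | intermediate
29 | methyl 4-hydroxy-3-{[(1R,2S,4aS,8aR)-1,2,4a-trimethyl-5-oxodecahydronaphthalen-1-yl]methyl}benzoate | O=C1CCC[C@@H]2[C@](C)(Cc3cc(C(=O)OC)ccc3O)[C@@H](C)CC[C@]12C | intermediate
30 | methyl 4-hydroxy-3-{[(1R,2S,4aS,8aR)-1,2,4a-trimethyl-5-methylidenedecahydronaphthalen-1-yl]methyl}benzoate | C=C1CCC[C@@H]2[C@](C)(Cc3cc(C(=O)OC)ccc3O)[C@@H](C)CC[C@]12C | target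

## Step count and least certain steps

Total: 19 steps. Longest linear sequence: 18 steps (steps 1–11 and 13–19); step 12 is a one-step side branch.

Step 14 (key step). The cycloaddition may be too slow, because both new bonds end at a fully substituted carbon and the Z-diene resists the s-cis conformation. If the temperature has to be raised, three processes can overtake ring closure: Lewis-acid-induced Z-to-E isomerisation of the enone (which would invert C9), ionisation of the dienylic C4–O bond, and the 1,5-hydrogen shift of the Z-diene. Fallback, setting out from 18: reduction with i-Bu2AlH (THF, −78 °C) gives the (Z)-trienal F1, whose smaller and more electrophilic formyl group replaces the aroyl group as activator. Me2AlCl-promoted cyclisation through the same transition-state geometry gives the decalin aldehyde F2. Addition of 21 (made as in step 13) to this neopentylic aldehyde gives the benzylic alcohol F3 as both C15 epimers, and Dess–Martin oxidation comes back to the route at 23.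

Step 5. Carbomagnesiation of a secondary propargylic alkoxide may be incomplete or may lose regiocontrol, and the alkenylmagnesium species may be protonated before iodinolysis. Fallback, setting out from 7: silylation (TBSCl, imidazole) gives the bis-silyl alkyne F4; n-BuLi then ClCO2Me gives the ynoate F5; syn-addition of Me2CuLi (THF, −78 °C, cold quench) gives the (Z)-enoate F6, with the ester carbon (future C7) cis to C4. Reduction with i-Bu2AlH gives the allylic alcohol F7, MnO2 gives the (Z)-enal F8, and E-selective Takai–Utimoto ethylidenation (CrCl2, CH3CHI2, THF) comes back to the route at 12, bypassing steps 5 to 7.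

Step 13. Addition of a hindered ortho-silyloxy arylmagnesium reagent to a hindered (Z)-2-methyl Weinreb amide may be slow, leaving time for self-condensation on the benzoate or for oxygen-to-carbon silyl migration in 21. Fallback, setting out from 17: saponification (LiOH, THF/MeOH/H2O) gives the acid F9, and EtSH/EDC/DMAP gives the thioester F10. The arylzinc iodide F11 is prepared from 20 (Zn dust, LiCl, THF) and coupled with F10 under Fukuyama conditions (PdCl2(PPh3)2, THF/toluene, rt), coming back to the route at 22. The zinc reagent does not attack esters, and the coupling is neutral.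

Step 17. The aryl carbonate may be cleaved by hydroxide or borate before the hindered C15 ketone is reduced, which would return the unreactive acylphenoxide; hydride delivery to the neopentylic C15 of the quinone methide may also be slow. Fallback, setting out from 25: NaBH4 (MeOH, 0 °C → rt) gives the triol F12 as both C15 epimers. Ionic hydrogenation (Et3SiH, CF3CO2H, CH2Cl2, 0 °C), followed by K2CO3/MeOH to cleave any C4 trifluoroacetate, comes back to the route at 28. The ortho oxygen stabilises the benzylic cation, but a 1,2-shift from C9 remains the risk that makes this the second choice.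

Step 19. The ylide may enolise the hindered C4 ketone towards C3 instead of adding, or may slowly attack the ester. Fallback, setting out from 29: Takai–Lombardo methylenation (Zn, CH2Br2, TiCl4, THF/CH2Cl2, 0 °C → rt), a non-basic gem-dimetallic reagent that is selective for ketones over esters, gives 30 directly with no new intermediate.

## Further compounds

F1 | step 14 | (2Z,7S,8Z,10E)-7-[(tert-butyldimethylsilyl)oxy]-2,8-dimethyldodeca-2,8,10-trienal | C/C=C/C=C(/C)[C@@H](O[Si](C)(C)C(C)(C)C)CCC/C=C(/C)C=O
F2 | step 14 | (1R,2S,4aS,5S,8aS)-5-[(tert-butyldimethylsilyl)oxy]-1,2,4a-trimethyl-1,2,4a,5,6,7,8,8a-octahydronaphthalene-1-carbaldehyde | CC(C)(C)[Si](C)(C)O[C@H]1CCC[C@@H]2[C@](C)(C=O)[C@@H](C)C=C[C@]12C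
F3 | step 14 | C15 alcohol corresponding to ketone 23 (both C15 epimers) | CC(C)(C)[Si](C)(C)O[C@H]1CCC[C@@H]2[C@](C)(C(O)c3cc(C(=O)OC)ccc3O[Si](C)(C)C(C)(C)C)[C@@H](C)C=C[C@]12C
F4 | step 5 | (3S)-3,7-bis[(tert-butyldimethylsilyl)oxy]hept-1-yne | C#C[C@@H](O[Si](C)(C)C(C)(C)C)CCCCO[Si](C)(C)C(C)(C)C
F5 | step 5 | methyl (4S)-4,8-bis[(tert-butyldimethylsilyl)oxy]oct-2-ynoate | COC(=O)C#C[C@@H](O[Si](C)(C)C(C)(C)C)CCCCO[Si](C)(C)C(C)(C)C
F6 | step 5 | methyl (2Z,4S)-4,8-bis[(tert-butyldimethylsilyl)oxy]-3-methyloct-2-enoate | COC(=O)/C=C(/C)[C@@H](O[Si](C)(C)C(C)(C)C)CCCCO[Si](C)(C)C(C)(C)C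
F7 | step 5 | (2Z,4S)-4,8-bis[(tert-butyldimethylsilyl)oxy]-3-methyloct-2-en-1-ol | OC/C=C(/C)[C@@H](O[Si](C)(C)C(C)(C)C)CCCCO[Si](C)(C)C(C)(C)C
F8 | step 5 | (2Z,4S)-4,8-bis[(tert-butyldimethylsilyl)oxy]-3-methyloct-2-enal | O=C/C=C(/C)[C@@H](O[Si](C)(C)C(C)(C)C)CCCCO[Si](C)(C)C(C)(C)C
F9 | step 13 | (2Z,7S,8Z,10E)-7-[(tert-butyldimethylsilyl)oxy]-2,8-dimethyldodeca-2,8,10-trienoic acid | C/C=C/C=C(/C)[C@@H](O[Si](C)(C)C(C)(C)C)CCC/C=C(/C)C(=O)O
F10 | step 13 | S-ethyl (2Z,7S,8Z,10E)-7-[(tert-butyldimethylsilyl)oxy]-2,8-dimethyldodeca-2,8,10-trienethioate | C/C=C/C=C(/C)[C@@H](O[Si](C)(C)C(C)(C)C)CCC/C=C(/C)C(=O)SCC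
F11 | step 13 | {2-[(tert-butyldimethylsilyl)oxy]-5-(methoxycarbonyl)phenyl}zinc iodide | COC(=O)c1ccc(O[Si](C)(C)C(C)(C)C)c([Zn]I)c1
F12 | step 17 | C15 alcohol corresponding to ketone 25 (both C15 epimers) | O[C@H]1CCC[C@@H]2[C@](C)(C(O)c3cc(C(=O)OC)ccc3O)[C@@H](C)CC[C@]12C
F0 | step 19 | none | none
A1 | alternative 1 | cis-fused 1-{[5-bromo-2-(methoxymethoxy)phenyl]methyl}-1,4a-dimethyl-3,4,4a,7,8,8a-hexahydronaphthalen-2(1H)-one | C1=CCC[C@@H]2[C@](C)(Cc3cc(Br)ccc3OCOC)C(=O)CC[C@]12C
A2 | alternative 1 | 3-{[5-bromo-2-(methoxymethoxy)phenyl]methyl}-3,5-dimethyl-2-vinylbicyclo[2.2.2]oct-5-en-2-ol, vinyl group and C3 methyl on the side of the ring alkene | C1C[C@@H]3C=C(C)[C@H]1[C@](C)(Cc4cc(Br)ccc4OCOC)[C@@]3(O)C=C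
A3 | alternative 2 | methyl 2-chloro-4-hydroxy-3-(decalinylcarbonyl)benzoate with the C4 ketone as ethylene ketal | O1CCOC12CCC[C@@H]3[C@](C)(C(=O)c4c(Cl)c(C(=O)OC)ccc4O)[C@@H](C)CC[C@]23C
A4 | alternative 2 | cis-decalin C15 carboxylic acid with the C4 ketone as ethylene ketal | O1CCOC12CCC[C@@H]3[C@](C)(C(=O)O)[C@@H](C)CC[C@]23C
A5 | alternative 2 | methyl 2-chloro-4-{[(trifluoromethyl)sulfonyl]oxy}-3-(trimethylsilyl)benzoate | COC(=O)c1ccc(OS(=O)(=O)C(F)(F)F)c([Si](C)(C)C)c1Cl
A6 | alternative 2 | methyl 2-chloro-3,4-didehydrobenzoate (aryne) | COC(=O)C1=C(Cl)C#CC=C1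
A7 | alternative 3 | cis-fused methyl 4-[(tert-butyldimethylsilyl)oxy]-3-[(1,2,4a-trimethyl-7-oxo-1,2,3,4,4a,7,8,8a-octahydronaphthalen-1-yl)methyl]benzoate | C1=CC(=O)C[C@@H]2[C@](C)(Cc3cc(C(=O)OC)ccc3O[Si](C)(C)C(C)(C)C)[C@@H](C)CC[C@]12C
A8 | alternative 3 | methyl 4-[(tert-butyldimethylsilyl)oxy]-3-[(3S)-3-methyl-2-methylidene-5-(1-methyl-4-oxocyclohexa-2,5-dien-1-yl)pentyl]benzoate | C=C(Cc1cc(C(=O)OC)ccc1O[Si](C)(C)C(C)(C)C)[C@@H](C)CCC1(C)C=CC(=O)C=C1
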